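## Analysis of the target

The target 17 is a flavone: benzo ring A is fused to 4-pyranone ring C (O1, C2, C3, C4=O, C4a, C8a), and aryl ring B sits on C2. It has no stereocentre, so the whole problem is the correct placement of six oxygen substituents. Ring A is substituted on five of its six carbons: C4a carries the C4 carbonyl carbon, C5 and C6 carry methoxy groups, C7 a free hydroxyl, C8a the ring oxygen O1, and only C8 carries hydrogen. Ring B has methoxy groups on C3' and C4' and a free hydroxyl on C5'. The sensitive points are the two phenols, the pyranone (opened by hot strong base), and the 5-OMe group, which lies peri to the C4 carbonyl and is stripped by chelating Lewis acids such as BCl3 or AlCl3. The difficulty is that the oxygens on C5, C6 and C7 are chemically alike, so partial alkylation of a polyphenol cannot be relied on to leave exactly the C7 hydroxyl free. The route rests on the fact that ring A is a hydroquinone monoether: the oxygen on C8a is para to the methoxy group on C6, C5–OMe lies between C4a and C6, and the C7 oxygen lies between C6 and the unsubstituted C8. This is the pattern formed when a 4-alkenyl-4-methoxycyclobutenone made from dimethyl squarate opens and recloses to a benzene ring, each oxygen coming from a different building block.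

## Retrosynthetic reasoning

**17 from 16.** The last bond cut is the O–C bond of a tert-butyl ether on the C7 oxygen. A group removed by protic acid at room temperature is wanted because such conditions leave aryl methyl ethers alone, the 5-OMe included. The tert-butyl group also corresponds to a purchasable vinyl ether (6). The ring B hydroxyl is carried free, which saves a protection and a deprotection.

**16 from 15.** Ring C is opened at O1–C2, and the C2=C3 unsaturation is traded for the enone of 2'-hydroxychalcone 15. This cut is preferred to C4–C4a, which would demand an acylation of a ring A phenol with an open regiochemical choice. The forward step has to close the ring 6-endo and remove two hydrogens.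

**15 from 13 and 14.** The enone double bond (the future C2–C3) is cut to methyl ketone 13 and aldehyde 14. Ring B is thereby bought with its substitution pattern complete, so no regiochemistry on ring B needs to be created. The forward reaction is a crossed aldol condensation between a ketone that enolizes on one side only and an aldehyde that cannot enolize.

**13 from 12.** The C4 carbonyl is masked as the thioketal of 12. The carbon that becomes C4 has to enter the synthesis as a nucleophile, and the thioketal is the form that tolerates the organolithium and thermal steps before it. The forward step only has to release the ketone without oxidizing a very electron-rich phenol.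

**12 from 9 (through 11 and 10).** This is the key disconnection. The C8a–C8 bond of ring A is cut and the ring is folded back to cyclobutenone 9, in which the future C8a and C6 are directly bonded. It is made here because it is the one cut that turns the four look-alike oxygens of ring A into four different precursors. C5–OMe is a squarate methoxy group, C6–OMe a capped tertiary alkoxide, the C7 oxygen an enol ether oxygen and the C8a hydroxyl a ketone oxygen. The forward reaction is a thermal ring opening to ketene 10, a six-electron closure to dienone 11 and enolization to 12.

**9 from 5 and 6 (through 7 and 8).** The bond between the quaternary ring carbon and the alkoxyvinyl carbon (the future C6–C7 bond) and the O–CH3 bond of the tertiary ether are cut. The forward step adds the lithiated vinyl ether 7 to the one carbonyl of dione 5 that is next to the methoxy-bearing carbon. The alkoxide 8 is then methylated in the same flask.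

**5 from 4, and 4 from 1 and 2 (through 3).** The bond between the ring and the thioketal carbon (the future C4a–C4 bond) is cut to lithiated dithiane 3 and dimethyl squarate 2. Addition gives 4, and acid moves the unsaturation so that the thioketal carbon ends up on the ring double bond of 5. All carbons and oxygens of ring A then come from 2, 1 and 6.

## Alternatives that were turned down

**Alternative 1:** Ring C would be cut at C1'–C2 and C2–C3, with carbon monoxide supplying C2. In the forward step zerovalent palladium (from Pd(dba)2 and a bisphosphine L2) inserts into aryl bromide A3 and takes up CO. The acyl complex ArCO–PdBrL2 then acylates the enolate of acetophenone A2 to give 1,3-diketone A1. Acid would then close ring C and remove both methoxymethyl groups in one flask.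
- For it: three components meet in one step, and the classical diketone is reached without an ester and a rearrangement. The end game from A2 is two steps where the chosen route needs four from 12, so on step economy of the ring C construction this alternative is the stronger one.
- Against it: it presupposes A2, a ring A ketone that already has the full 5,6-dimethoxy-7-O-protected pattern. The main difficulty is therefore left unsolved, and A2 would have to come from selective alkylations of a polyphenol or from the benzannulation chosen here.
- Mechanistic concerns: the phenoxide of A2 competes with the enolate for the acyl complex, the enolate of a 2,6-disubstituted aryl ketone is a hindered nucleophile, the diketone product consumes base, and the electron-rich bromide A3 adds slowly to palladium under CO.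
- Comparison: the chosen strategy offers a ring A whose oxygens are differentiated by construction and a finish by condensation chemistry with no catalyst to inhibit.

**Alternative 2:** Ring C would be cut at O1–C8a and C4–C4a on one side and at O1–C2 on the other. CsF would release the ring A aryne from silyl triflate A5. The carboxylate of arylpropiolic acid A6 adds to the aryne, and the aryl anion attacks the acyl carbon (a formal insertion into the acid C–O bond) to give an ortho-hydroxyaryl ynone. The phenoxide then closes ring C by 6-endo addition to give dibenzyl ether A4, and hydrogenolysis (H2, Pd/C) would finish.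
- For it: two bonds to ring A and all of ring C form in one nearly neutral operation. The regiochemistry is well set up, since the oxygen nucleophile should add at C8a, remote from the C5 methoxy group, leaving the aryl anion on C4a beside that inductively stabilizing substituent.
- Against it: A5 is a pentasubstituted benzene. Its preparation (a differentiated trioxygenated phenol, ortho-halogenation at the right carbon, silylation with silyl migration, triflation) costs more steps than the whole of ring A does in the chosen route, and again needs the three neighbouring oxygens told apart beforehand.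
- Mechanistic concerns: the aryl anion can be protonated by the acid before it reaches the carbonyl, which gives an aryl ester and not the ketone, and the ynone can close 5-exo to an aurone.
- Comparison: on convergence and mildness of the final bond formation it is as good as or better than the chosen route. The chosen route is preferred because its ring A precursor is three steps from purchasable reagents.

**Alternative 3:** Ring C would be cut at C4a–C4 and C4–C3, with carbon monoxide as C4, and at O1–C2. Iodophenol A8, CO and arylacetylene A9 would combine under PdCl2(PPh3)2 and an amine base. Oxidative addition, CO insertion and coupling to the alkyne give an ortho-hydroxyaryl ynone, which cyclizes to bis-silyl ether A7. Fluoride would then free both phenols.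
- For it: ring C is assembled in one step from two halves of similar size, the fluoride deprotection cannot touch the 5-OMe group, and A9 is a short homologation away from aldehyde 14.
- Against it: A8 needs iodine on the carbon between the hydroxyl and a methoxy group. The other ortho position, between the hydroxyl and the silyloxy group, is equally activated, so the ring A problem returns as a regiochemical one.
- Mechanistic concerns: the iodide is electron-rich and flanked on both sides, so oxidative addition and CO insertion are slow and direct alkynylation without CO (leading to a 2-arylbenzofuran) competes. The ynone may close 5-exo, and phenolic silyl ethers are at risk under warm amine base.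
- Comparison: the alternative is shorter once A8 is in hand. The chosen route has no positional selectivity on an existing arene to win, because ring A is built with its substituents already in place.

Key step: step 4

Remark on the chemistry: tert-butyl vinyl ether is assumed to undergo α-lithiation as ethyl and methyl vinyl ethers do. Compounds 4, 8 and 9 each carry one stereocentre, are formed racemic and lose it before the aromatic stage, so no stereocontrol is needed.

## Route

Step 1
Reactants: 1 2-methyl-1,3-dithiane; 2 dimethyl squarate (3,4-dimethoxycyclobut-3-ene-1,2-dione)
Product: 4 4-hydroxy-2,3-dimethoxy-4-(2-methyl-1,3-dithian-2-yl)cyclobut-2-en-1-one (racemic), via 2-lithio-2-methyl-1,3-dithiane 3 (not isolated)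
Conditions: n-BuLi, THF, −30 °C; then added to 2 in THF, −78 °C; aq. NH4Cl
Reagents that add atoms: none
Why: Corey–Seebach umpolung: deprotonation at C2 of the dithiane gives an acyl anion equivalent that adds 1,2 to one carbonyl of the squarate at −78 °C; adding the organolithium to the squarate keeps the electrophile in excess so the adduct is not attacked twice. The new carbinol centre is racemic and disappears in step 2.

Step 2
Reactants: 4 4-hydroxy-2,3-dimethoxy-4-(2-methyl-1,3-dithian-2-yl)cyclobut-2-en-1-one
Product: 5 3-methoxy-4-(2-methyl-1,3-dithian-2-yl)cyclobut-3-ene-1,2-dione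
Conditions: conc. HCl (cat.), CH2Cl2, 0 °C → rt
Reagents that add atoms: water, O (supplies the new carbonyl oxygen; the tertiary hydroxyl leaves as water)
Why: Acid-induced allylic transposition of a squarate 1,2-adduct: the hydroxyl ionizes with push from the enol ether oxygen two carbons away, water adds to the oxocarbenium carbon and methanol is lost, which places the thioketal carbon on the ring double bond. Because the vinylogous oxygen and not sulfur drives the ionization, a short cold exposure to catalytic acid should leave the dithiane ring intact.

Step 3
Reactants: 6 tert-butyl vinyl ether; 5 3-methoxy-4-(2-methyl-1,3-dithian-2-yl)cyclobut-3-ene-1,2-dione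
Product: 9 4-(1-tert-butoxyethenyl)-3,4-dimethoxy-2-(2-methyl-1,3-dithian-2-yl)cyclobut-2-en-1-one (racemic), via (1-tert-butoxyethenyl)lithium 7 (not isolated), via lithium tertiary alkoxide 8 (not isolated)
Conditions: 6, t-BuLi, THF, −78 → 0 °C; 5, THF, −78 °C; MeOTf (1.1 equiv), −78 °C; Et3N, then aq. NaHCO3
Reagents that add atoms: methyl trifluoromethanesulfonate, COS(=O)(=O)C(F)(F)F
Why: α-Lithiation of the vinyl ether gives an alkenyllithium that adds 1,2 to the carbonyl next to the methoxy-bearing carbon, because that carbonyl is an ordinary ketone while the other is a vinylogous ester and is shielded by the thioketal. Williamson-type O-methylation of the anionic alkoxide in the same flask should outrun S-methylation of the neutral, hindered thioketal at −78 °C, and Et3N destroys leftover triflate before warming. The quaternary centre is racemic and is lost in step 4.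

Step 4
Reactants: 9 4-(1-tert-butoxyethenyl)-3,4-dimethoxy-2-(2-methyl-1,3-dithian-2-yl)cyclobut-2-en-1-one
Product: 12 5-tert-butoxy-3,4-dimethoxy-2-(2-methyl-1,3-dithian-2-yl)phenol, via dienylketene 10 (not isolated), via cyclohexa-2,4-dienone 11 (not isolated)
Conditions: toluene (degassed, 0.02 M), Ar, base-washed glassware, 110 °C
Reagents that add atoms: none
Why: This is a Moore rearrangement, the thermal ring expansion of a squarate-derived 4-alkenyl-4-alkoxycyclobutenone to a hydroquinone monoether. Heating causes conrotatory 4π electrocyclic opening of the bond between the carbonyl carbon and the quaternary carbon to give the conjugated ketene 10. Ring A then closes by a disrotatory 6π electrocyclization in which the ketene carbon (the future C8a) bonds to the CH2 terminus of the enol ether (the future C8) to give dienone 11, and irreversible enolization aromatizes it to phenol 12. No stereocentre is formed and the single centre of 9 is destroyed. The selectivity needed is torquoselectivity: the methoxy group on the quaternary carbon must turn outward so that the alkoxyvinyl group ends up cis to the ketene, and the strong preference of oxygen donors for outward rotation in cyclobutene openings secures this; a molecule that opens the other way can only reclose to 9 and open again. The positions of the ring A substituents (C5 and C6 methoxy groups from the squarate oxygen and the capped alkoxide, the C7 oxygen from the enol ether, the C8a hydroxyl from the ketone, the masked acetyl on C4a) were fixed in steps 1 to 3 and cannot scramble here. Neutral conditions at 110 °C lie well below the temperature at which a tert-butyl ether loses 2-methylpropene, and the thioketal is thermally inert.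

Step 5
Reactants: 12 5-tert-butoxy-3,4-dimethoxy-2-(2-methyl-1,3-dithian-2-yl)phenol
Product: 13 1-(4-tert-butoxy-6-hydroxy-2,3-dimethoxyphenyl)ethan-1-one
Conditions: MeI (excess), CaCO3, MeCN/H2O (4:1), 45 °C
Reagents that add atoms: water, O
Why: Alkylative thioketal hydrolysis: S-methylation makes sulfur a leaving group and the benzylic thionium ion, stabilized by the ortho-hydroxy, ortho-methoxy and para-tert-butoxy groups, is captured by water. A non-oxidative method is chosen because halogen-based oxidants would turn the 4-methoxyphenol into a quinone; CaCO3 keeps the medium too weakly basic for O-methylation of the phenol and takes up the HI that would attack the tert-butyl ether.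

Step 6
Reactants: 13 1-(4-tert-butoxy-6-hydroxy-2,3-dimethoxyphenyl)ethan-1-one; 14 3-hydroxy-4,5-dimethoxybenzaldehyde
Product: 15 (2E)-1-(4-tert-butoxy-6-hydroxy-2,3-dimethoxyphenyl)-3-(3-hydroxy-4,5-dimethoxyphenyl)prop-2-en-1-one
Conditions: KOH (aq. 50%), EtOH, rt; then 1 M HCl, 0 °C, to pH 5–6
Reagents that add atoms: none
Why: Claisen–Schmidt condensation: the enolate of the hydroxyacetophenone adds to the non-enolizable aldehyde and E1cB loss of hydroxide gives the thermodynamically preferred E-enone. The phenoxide of 14 is meta to the formyl group and does not deactivate it by conjugation, as in the same reaction of isovanillin; the tert-butyl ether is inert to hydroxide.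

Step 7
Reactants: 15 (2E)-1-(4-tert-butoxy-6-hydroxy-2,3-dimethoxyphenyl)-3-(3-hydroxy-4,5-dimethoxyphenyl)prop-2-en-1-one
Product: 16 7-tert-butoxy-2-(3-hydroxy-4,5-dimethoxyphenyl)-5,6-dimethoxy-4H-chromen-4-one
Conditions: I2 (10 mol%), DMSO, 120 °C; aq. Na2S2O3
Reagents that add atoms: none
Why: Iodine-catalysed oxidative cyclization of a 2'-hydroxychalcone: 6-endo-trig oxa-Michael closure and iodination at C3 followed by loss of HI give the chromone, with DMSO reoxidizing HI to I2; 2'-hydroxy-6'-methoxychalcones are standard substrates. Only a catalytic amount of iodine is present, which limits ring iodination of the free phenol, and any tert-butyl ether lost to HI only anticipates step 8.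

Step 8
Reactants: 16 7-tert-butoxy-2-(3-hydroxy-4,5-dimethoxyphenyl)-5,6-dimethoxy-4H-chromen-4-one
Product: 17 7-hydroxy-2-(3-hydroxy-4,5-dimethoxyphenyl)-5,6-dimethoxy-4H-chromen-4-one (7,5'-dihydroxy-5,6,3',4'-tetramethoxyflavone)
Conditions: TFA/CH2Cl2 (1:4), 0 °C → rt
Reagents that add atoms: none
Why: Acidolysis of an aryl tert-butyl ether by E1 loss of the tert-butyl cation as 2-methylpropene; protic acid at room temperature does not cleave aryl methyl ethers, the 5-OMe peri to the carbonyl included, which is why chelating Lewis acids are avoided.

## Compound list

1 | 2-methyl-1,3-dithiane | CC1SCCCS1 | starting material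
2 | dimethyl squarate (3,4-dimethoxycyclobut-3-ene-1,2-dione) | COC1=C(OC)C(=O)C1=O | starting material
3 | 2-lithio-2-methyl-1,3-dithiane | [Li]C1(C)SCCCS1 | intermediate (not isolated)
4 | 4-hydroxy-2,3-dimethoxy-4-(2-methyl-1,3-dithian-2-yl)cyclobut-2-en-1-one (racemic) | COC1=C(OC)C(O)(C2(C)SCCCS2)C1=O | intermediate
5 | 3-methoxy-4-(2-methyl-1,3-dithian-2-yl)cyclobut-3-ene-1,2-dione | COC1=C(C2(C)SCCCS2)C(=O)C1=O | intermediate
6 | tert-butyl vinyl ether (2-(ethenyloxy)-2-methylpropane) | C=COC(C)(C)C | starting material
7 | (1-tert-butoxyethenyl)lithium | [Li]C(=C)OC(C)(C)C | intermediate (not isolated)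
8 | lithium 1-(1-tert-butoxyethenyl)-2-methoxy-3-(2-methyl-1,3-dithian-2-yl)-4-oxocyclobut-2-en-1-olate (racemic) | [Li+].[O-]C1(C(=C)OC(C)(C)C)C(OC)=C(C2(C)SCCCS2)C1=O | intermediate (not isolated)
9 | 4-(1-tert-butoxyethenyl)-3,4-dimethoxy-2-(2-methyl-1,3-dithian-2-yl)cyclobut-2-en-1-one (racemic) | COC1=C(C2(C)SCCCS2)C(=O)C1(OC)C(=C)OC(C)(C)C | intermediate
10 | (3Z)-5-tert-butoxy-3,4-dimethoxy-2-(2-methyl-1,3-dithian-2-yl)hexa-1,3,5-trien-1-one | O=C=C(C1(C)SCCCS1)/C(OC)=C(OC)\C(=C)OC(C)(C)C | intermediate (not isolated)
11 | 5-tert-butoxy-3,4-dimethoxy-2-(2-methyl-1,3-dithian-2-yl)cyclohexa-2,4-dien-1-one | O=C1CC(OC(C)(C)C)=C(OC)C(OC)=C1C2(C)SCCCS2 | intermediate (not isolated)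
12 | 5-tert-butoxy-3,4-dimethoxy-2-(2-methyl-1,3-dithian-2-yl)phenol | CC1(SCCCS1)c2c(O)cc(OC(C)(C)C)c(OC)c2OC | intermediate
13 | 1-(4-tert-butoxy-6-hydroxy-2,3-dimethoxyphenyl)ethan-1-one | CC(=O)c1c(O)cc(OC(C)(C)C)c(OC)c1OC | intermediate
14 | 3-hydroxy-4,5-dimethoxybenzaldehyde | COc1cc(C=O)cc(O)c1OC | starting material
15 | (2E)-1-(4-tert-butoxy-6-hydroxy-2,3-dimethoxyphenyl)-3-(3-hydroxy-4,5-dimethoxyphenyl)prop-2-en-1-one | COc1cc(/C=C/C(=O)c2c(O)cc(OC(C)(C)C)c(OC)c2OC)cc(O)c1OC | intermediate
16 | 7-tert-butoxy-2-(3-hydroxy-4,5-dimethoxyphenyl)-5,6-dimethoxy-4H-chromen-4-one | COc1cc(-c2cc(=O)c3c(OC)c(OC)c(OC(C)(C)C)cc3o2)cc(O)c1OC | intermediate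
17 | 7-hydroxy-2-(3-hydroxy-4,5-dimethoxyphenyl)-5,6-dimethoxy-4H-chromen-4-one | COc1cc(-c2cc(=O)c3c(OC)c(OC)c(O)cc3o2)cc(O)c1OC | target

## Step count and least certain steps

Total step count: 8. Longest linear sequence: 8 steps (from 1 and 2 to 17); 6 and 14 enter as purchased reagents.

**Step 4 (key step).**
- What may go wrong: loss of 2-methylpropene from the tert-butyl enol ether (acid traces on glass, prolonged heating) before the four-membered ring opens, which removes the alkene needed for closure. Crowding by the tert-butoxy group may also slow the s-cis arrangement required for 6π closure, so that the ketene is consumed by moisture or by dimerization.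
- Fallback (change of enol ether): it sets out from 5. Methoxymethyl vinyl ether F1 (a known reagent, made separately) would be lithiated with sec-BuLi in THF at −78 °C to [1-(methoxymethoxy)ethenyl]lithium F2. This is added to 5 and capped with MeOTf as in step 3 to give the methoxymethyl cyclobutenone F3. Heating in toluene would give the phenol F4, MeI/CaCO3 the acetophenone F5 (the same substance as A2), condensation with 14 the chalcone F6, and I2/DMSO the flavone F7. HCl in MeOH at 40 °C then removes the acetal, and the route is rejoined at 17. The methoxymethyl group is smaller, cannot eliminate an alkene, and is stable to the base and labile to the final acid as tert-butyl is.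

**Step 3.**
- What may go wrong: S-methylation of the thioketal by MeOTf in competition with O-methylation of the hindered tertiary alkoxide, since thioketals are alkylated by this reagent once the mixture warms, followed by loss of the dithiane on work-up. Incomplete α-lithiation of the bulky vinyl ether is the second concern.
- Fallback (no triflate; the methyl group is placed later under chelation control): it sets out from 5 and 7. Alkoxide 8 is quenched with aq. NH4Cl to give the tertiary alcohol F8. Heating as in step 4 would give the hydroquinone F9, and MeI/CaCO3 in aqueous MeCN would free the ketone to give the dihydroxyacetophenone F10. MeI (1 equiv) with K2CO3 in acetone should then methylate only the hydroxyl that is not hydrogen-bonded to the acetyl group, returning to the route at 13.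

**Step 5.**
- What may go wrong: slow S-alkylation at the fully substituted, hindered thioketal, so that long heating with MeI allows O-methylation of the phenol or acid-induced loss of the tert-butyl group. The faster oxidative reagents cannot be used on the free 4-methoxyphenol, which they would oxidize to a quinone.
- Fallback (mask the phenol, then hydrolyse oxidatively): it sets out from 12. Ac2O/pyridine gives the aryl acetate F11. PhI(OCOCF3)2 with NaHCO3 in aqueous MeCN at 0 °C would then remove the thioketal to give the acetoxy ketone F12, and K2CO3 in MeOH cleaves the acetate, returning at 13.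

**Step 7.**
- What may go wrong: electrophilic iodination of the electron-rich phenolic ring B, and HI-promoted loss of the tert-butyl group at 120 °C, which gives mixtures of protected and unprotected material.
- Fallback (cyclize first, dehydrogenate second, no iodine): it sets out from 15. NaOAc in refluxing EtOH would close the chalcone by oxa-Michael addition to the flavanone F13, and DDQ in dioxane at reflux would dehydrogenate C2–C3, returning at 16.

Further compounds
F1 | step 4 | methoxymethyl vinyl ether ((methoxymethoxy)ethene) | C=COCOC
F2 | step 4 | [1-(methoxymethoxy)ethenyl]lithium | [Li]C(=C)OCOC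
F3 | step 4 | 3,4-dimethoxy-4-[1-(methoxymethoxy)ethenyl]-2-(2-methyl-1,3-dithian-2-yl)cyclobut-2-en-1-one (racemic) | COC1=C(C2(C)SCCCS2)C(=O)C1(OC)C(=C)OCOC
F4 | step 4 | 3,4-dimethoxy-5-(methoxymethoxy)-2-(2-methyl-1,3-dithian-2-yl)phenol | CC1(SCCCS1)c2c(O)cc(OCOC)c(OC)c2OC
F5 | step 4 | 1-[6-hydroxy-2,3-dimethoxy-4-(methoxymethoxy)phenyl]ethan-1-one | CC(=O)c1c(O)cc(OCOC)c(OC)c1OC
F6 | step 4 | (2E)-1-[6-hydroxy-2,3-dimethoxy-4-(methoxymethoxy)phenyl]-3-(3-hydroxy-4,5-dimethoxyphenyl)prop-2-en-1-one | COCOc1cc(O)c(C(=O)/C=C/c2cc(O)c(OC)c(OC)c2)c(OC)c1OC
F7 | step 4 | 2-(3-hydroxy-4,5-dimethoxyphenyl)-5,6-dimethoxy-7-(methoxymethoxy)-4H-chromen-4-one | COCOc1cc2oc(-c3cc(O)c(OC)c(OC)c3)cc(=O)c2c(OC)c1OC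
F8 | step 3 | 4-(1-tert-butoxyethenyl)-4-hydroxy-3-methoxy-2-(2-methyl-1,3-dithian-2-yl)cyclobut-2-en-1-one (racemic) | COC1=C(C2(C)SCCCS2)C(=O)C1(O)C(=C)OC(C)(C)C
F9 | step 3 | 5-tert-butoxy-3-methoxy-2-(2-methyl-1,3-dithian-2-yl)benzene-1,4-diol | CC1(SCCCS1)c2c(O)cc(OC(C)(C)C)c(O)c2OC
F10 | step 3 | 1-(4-tert-butoxy-3,6-dihydroxy-2-methoxyphenyl)ethan-1-one | CC(=O)c1c(O)cc(OC(C)(C)C)c(O)c1OC
F11 | step 5 | 5-tert-butoxy-3,4-dimethoxy-2-(2-methyl-1,3-dithian-2-yl)phenyl acetate | CC(=O)Oc1cc(OC(C)(C)C)c(OC)c(OC)c1C2(C)SCCCS2
F12 | step 5 | 2-acetyl-5-tert-butoxy-3,4-dimethoxyphenyl acetate | CC(=O)Oc1cc(OC(C)(C)C)c(OC)c(OC)c1C(C)=O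
F13 | step 7 | 7-tert-butoxy-2-(3-hydroxy-4,5-dimethoxyphenyl)-5,6-dimethoxy-2,3-dihydro-4H-chromen-4-one (racemic) | COc1cc(C2CC(=O)c3c(OC)c(OC)c(OC(C)(C)C)cc3O2)cc(O)c1OC
A1 | alternative 1 | 1-[2-hydroxy-5,6-dimethoxy-4-(methoxymethoxy)phenyl]-3-[3,4-dimethoxy-5-(methoxymethoxy)phenyl]propane-1,3-dione | COCOc1cc(O)c(C(=O)CC(=O)c2cc(OC)c(OC)c(OCOC)c2)c(OC)c1OC
A2 | alternative 1 | 1-[6-hydroxy-2,3-dimethoxy-4-(methoxymethoxy)phenyl]ethan-1-one | CC(=O)c1c(O)cc(OCOC)c(OC)c1OC
A3 | alternative 1 | 5-bromo-1,2-dimethoxy-3-(methoxymethoxy)benzene | COCOc1cc(Br)cc(OC)c1OC
A4 | alternative 2 | 7-(benzyloxy)-2-[3-(benzyloxy)-4,5-dimethoxyphenyl]-5,6-dimethoxy-4H-chromen-4-one | COc1cc(-c2cc(=O)c3c(OC)c(OC)c(OCc4ccccc4)cc3o2)cc(OCc2ccccc2)c1OC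
A5 | alternative 2 | 4-(benzyloxy)-2,3-dimethoxy-6-(trimethylsilyl)phenyl trifluoromethanesulfonate | COc1c(OC)c(OCc2ccccc2)cc([Si](C)(C)C)c1OS(=O)(=O)C(F)(F)F
A6 | alternative 2 | 3-[3-(benzyloxy)-4,5-dimethoxyphenyl]prop-2-ynoic acid | COc1cc(C#CC(=O)O)cc(OCc2ccccc2)c1OC
A7 | alternative 3 | 2-{3,4-dimethoxy-5-[(triisopropylsilyl)oxy]phenyl}-5,6-dimethoxy-7-[(triisopropylsilyl)oxy]-4H-chromen-4-one | COc1cc(-c2cc(=O)c3c(OC)c(OC)c(O[Si](C(C)C)(C(C)C)C(C)C)cc3o2)cc(O[Si](C(C)C)(C(C)C)C(C)C)c1OC
A8 | alternative 3 | 2-iodo-3,4-dimethoxy-5-[(triisopropylsilyl)oxy]phenol | COc1c(I)c(O)cc(O[Si](C(C)C)(C(C)C)C(C)C)c1OC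
A9 | alternative 3 | (5-ethynyl-2,3-dimethoxyphenoxy)triisopropylsilane | COc1cc(C#C)cc(O[Si](C(C)C)(C(C)C)C(C)C)c1OC
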